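The route rests on cutting the C2–C3 bond of the cyclopentane ring (C1, C2, C3, C3a, C7a). C2 is the only non-stereogenic atom of that ring. A trans ring fusion cannot arise by attack on an sp2 C3a or C7a, so both fusion centres are fixed first on a cyclohexanone, by anti conjugate addition and anti enolate trapping. The key step is a reductive decarboxylative radical cyclisation. A primary C2 radical, released from a butanoic acid arm on C7a, adds 5-exo-dig to an ethynyl group on C3a. This one operation removes the activating carboxyl carbon and closes the trans-hydrindane. The precursor is a monocyclic, fully substituted keto acid.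

Key step: step 8

Remark: the locants C1–C7a are those of the hexahydro-1H-indene core of the target. They are used for the corresponding atoms of all intermediates (C4 quaternary, C5 phenyl-bearing, C3a/C7a ring fusion).

Step 1
Reactants: 1 (E)-1-methoxy-3-(trimethylsilyloxy)buta-1,3-diene; 2 2-ethylacrolein
Product: 4 rac-1-ethyl-4-oxocyclohex-2-ene-1-carbaldehyde, via silyl enol ether cycloadduct 3 (not isolated)
Conditions: toluene, 80 °C; then 0.1 M HCl, THF, 0 °C
Reagents that add atoms: none
Why: Diels–Alder reaction in which the 1-methoxy-3-silyloxy pattern directs the diene C4 terminus to the CH2 of the enal, and dilute acid then hydrolyses the silyl enol ether and eliminates methanol to the enone; the stereocentre is erased in step 3 and needs no control.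

Step 2
Reactants: 4 rac-1-ethyl-4-oxocyclohex-2-ene-1-carbaldehyde; 5 ethyl 2-(triphenyl-λ5-phosphanylidene)propanoate
Product: 6 rac-ethyl (2E)-3-(1-ethyl-4-oxocyclohex-2-en-1-yl)-2-methylprop-2-enoate
Conditions: toluene, 110 °C
Reagents that add atoms: none
Why: Wittig olefination with a stabilised ylide attacks only the aldehyde, not the enone, and should give the (E)-trisubstituted enoate as is usual for stabilised ylides.

Step 3
Reactants: 6 rac-ethyl (2E)-3-(1-ethyl-4-oxocyclohex-2-en-1-yl)-2-methylprop-2-enoate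
Product: 7 ethyl (2E)-3-(1-ethyl-4-oxocyclohexa-2,5-dien-1-yl)-2-methylprop-2-enoate (achiral)
Conditions: IBX, DMSO, 80 °C
Reagents that add atoms: none
Why: IBX dehydrogenation at the only remaining CH2–CH2 unit next to the ketone gives the cross-conjugated dienone, which is achiral because the two ring halves are now identical.

Step 4
Reactants: 7 ethyl (2E)-3-(1-ethyl-4-oxocyclohexa-2,5-dien-1-yl)-2-methylprop-2-enoate; 8 phenylboronic acid
Product: 9 ethyl (2E)-3-[(1S,6S)-1-ethyl-4-oxo-6-phenylcyclohex-2-en-1-yl]-2-methylprop-2-enoate (phenyl cis to ethyl)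
Conditions: Rh(acac)(C2H4)2 (3 mol %), (S)-BINAP, 8 (1.1 equiv), dioxane/H2O 10:1, 60 °C
Reagents that add atoms: none
Why: Hayashi–Miyaura asymmetric 1,4-addition used as a desymmetrisation, in which the aryl-rhodium species can reach only the ring face anti to the bulky alkenyl group at C4 (phenyl ends cis to ethyl), and (S)-BINAP, in the sense known for cyclohex-2-enone, selects the enantiotopic C=C for which this face is the matched one, so that C4 (S) and C5 (S) are set together.

Step 5
Reactants: 9 ethyl (2E)-3-[(1S,6S)-1-ethyl-4-oxo-6-phenylcyclohex-2-en-1-yl]-2-methylprop-2-enoate; 10 ethynylmagnesium bromide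
Product: 11 ethyl (2E)-3-[(1S,2S,6S)-4-(tert-butyldimethylsilyloxy)-1-ethyl-2-ethynyl-6-phenylcyclohex-3-en-1-yl]-2-methylprop-2-enoate (ethynyl trans to ethyl and phenyl)
Conditions: HC≡CMgBr, ZnBr2, THF, 0 °C; then 9, TBSOTf, Et2O/THF, −40 °C
Reagents that add atoms: tert-butyldimethylsilyl trifluoromethanesulfonate, CC(C)(C)[Si](C)(C)OS(=O)(=O)C(F)(F)F
Why: Silyl-triflate-promoted conjugate addition of an alkynylzinc halide, in which the half-chair with phenyl and the alkenyl group equatorial holds ethyl axial, so axial attack at C3a comes from the face anti to ethyl and puts the slim ethynyl group trans to ethyl and phenyl, while silylation traps the enolate regiospecifically towards C7a.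

Step 6
Reactants: 11 ethyl (2E)-3-[(1S,2S,6S)-4-(tert-butyldimethylsilyloxy)-1-ethyl-2-ethynyl-6-phenylcyclohex-3-en-1-yl]-2-methylprop-2-enoate; 12 (E)-but-2-enal
Product: 13 ethyl (2E)-3-[(1S,2S,3R,6S)-1-ethyl-2-ethynyl-4-oxo-3-[(2R)-4-oxobutan-2-yl]-6-phenylcyclohexyl]-2-methylprop-2-enoate
Conditions: (2S,5S)-5-benzyl-2-tert-butyl-3-methylimidazolidin-4-one·2,4-dinitrobenzoic acid (20 mol %), CH2Cl2/H2O, −40 °C
Reagents that add atoms: none
Why: Organocatalytic Mukaiyama–Michael addition in which the enol ether reacts through the face anti to the neighbouring pseudo-axial ethynyl group (trans relation at C3a/C7a) and the imidazolidinone iminium ion exposes one face of the enal β-carbon, in the sense known for carbon nucleophiles and but-2-enal, which sets C1 as (R).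

Step 7
Reactants: 13 ethyl (2E)-3-[(1S,2S,3R,6S)-1-ethyl-2-ethynyl-4-oxo-3-[(2R)-4-oxobutan-2-yl]-6-phenylcyclohexyl]-2-methylprop-2-enoate
Product: 14 (3R)-3-[(1R,2S,3S,4S)-3-[(1E)-3-ethoxy-2-methyl-3-oxoprop-1-en-1-yl]-3-ethyl-2-ethynyl-6-oxo-4-phenylcyclohexyl]butanoic acid
Conditions: NaClO2, NaH2PO4, 2-methylbut-2-ene, t-BuOH/H2O, 0 °C
Reagents that add atoms: sodium chlorite, [Na+].[O-]Cl=O
Why: Pinnick oxidation converts the aldehyde into the acid under buffered, weakly acidic conditions that leave the alkyne, the enoate and the epimerisable C7a centre untouched.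

Step 8
Reactants: 14 (3R)-3-[(1R,2S,3S,4S)-3-[(1E)-3-ethoxy-2-methyl-3-oxoprop-1-en-1-yl]-3-ethyl-2-ethynyl-6-oxo-4-phenylcyclohexyl]butanoic acid
Product: 16 ethyl (2E)-3-[(1R,3aS,4S,5S,7aR)-4-ethyl-1-methyl-3-methylidene-7-oxo-5-phenyloctahydro-1H-inden-4-yl]-2-methylprop-2-enoate, via N-acyloxyphthalimide 15 (not isolated)
Conditions: N-hydroxyphthalimide, DIC, DMAP (cat.), CH2Cl2, rt; then Ru(bpy)3(PF6)2 (1 mol %), diethyl 2,6-dimethyl-1,4-dihydropyridine-3,5-dicarboxylate (1.5 equiv), CH2Cl2 (0.005 M), blue LEDs, rt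
Reagents that add atoms: none
Why: Single-electron reduction of the N-acyloxyphthalimide 15 by the photoreduced ruthenium complex splits the N–O bond, loss of CO2 frees the primary C2 radical, this adds to the inner alkyne carbon, and the vinyl radical formed takes a hydrogen atom from the dihydropyridine. The closest known reaction type is the reductive decarboxylative radical cyclisation of redox-active esters, in essence a hex-5-ynyl radical cyclisation. The cyclopentane is closed in the 5-exo-dig mode at the C2–C3 bond. No new stereocentre is formed: C1, C3a and C7a are carried over untouched, so the trans ring fusion is simply the trans relation of the two arms, which must both be equatorial in the reacting chair. The step needs 5-exo rather than 6-endo closure and a cyclisation faster than hydrogen transfer to the open radical; the first is secured by the terminal alkyne and the three-atom link, the second by high dilution and a slow hydrogen donor. Ketone, enoate and phenyl groups are inert to the nucleophilic primary radical under these neutral conditions.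

Step 9
Reactants: 16 ethyl (2E)-3-[(1R,3aS,4S,5S,7aR)-4-ethyl-1-methyl-3-methylidene-7-oxo-5-phenyloctahydro-1H-inden-4-yl]-2-methylprop-2-enoate
Product: 17 ethyl (2E)-3-[(1R,3R,3aR,4S,5S,7aR)-4-ethyl-1,3-dimethyl-7-oxo-5-phenyloctahydro-1H-inden-4-yl]-2-methylprop-2-enoate
Conditions: H2 (1 atm), RhCl(PPh3)3 (10 mol %), benzene, rt
Reagents that add atoms: none
Why: Homogeneous hydrogenation reduces only the 1,1-disubstituted C=C, not the hindered trisubstituted enoate, and the bulky catalyst should approach the face that carries H-3a because the other face is covered by the axial alkenyl group on C4, so the new C3–H is cis to H-3a and C3 becomes (R).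

Step 10
Reactants: 17 ethyl (2E)-3-[(1R,3R,3aR,4S,5S,7aR)-4-ethyl-1,3-dimethyl-7-oxo-5-phenyloctahydro-1H-inden-4-yl]-2-methylprop-2-enoate
Product: 18 ethyl (2E)-3-[(1R,3R,3aR,4S,5S,7aR)-4-ethyl-1,3-dimethyl-5-phenyl-7-(trifluoromethanesulfonyloxy)-2,3,3a,4,5,7a-hexahydro-1H-inden-4-yl]-2-methylprop-2-enoate
Conditions: KN(SiMe3)2, THF, −78 °C; then PhNTf2
Reagents that add atoms: N-phenylbis(trifluoromethanesulfonimide), O=S(=O)(N(c1ccccc1)S(=O)(=O)C(F)(F)F)C(F)(F)F
Why: Kinetic enolisation with a bulky amide base removes a proton from the C6 methylene rather than the tertiary C7a–H, and O-sulfonylation fixes the C6=C7 enol triflate without touching C7a.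

Step 11
Reactants: 18 ethyl (2E)-3-[(1R,3R,3aR,4S,5S,7aR)-4-ethyl-1,3-dimethyl-5-phenyl-7-(trifluoromethanesulfonyloxy)-2,3,3a,4,5,7a-hexahydro-1H-inden-4-yl]-2-methylprop-2-enoate
Product: 19 ethyl (2E)-3-[(1R,3R,3aR,4S,5S,7aR)-4-ethyl-1,3,7-trimethyl-5-phenyl-2,3,3a,4,5,7a-hexahydro-1H-inden-4-yl]-2-methylprop-2-enoate
Conditions: Me2Zn, Pd(PPh3)4 (5 mol %), THF, 0 °C to rt
Reagents that add atoms: dimethylzinc, C[Zn]C
Why: Negishi cross-coupling of the enol triflate with dimethylzinc replaces C–O by C–CH3 with retention of the double bond position and tolerates the ester.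

Step 12
Reactants: 19 ethyl ester of the target
Product: 20 (2E)-3-[(1R,3R,3aR,4S,5S,7aR)-4-ethyl-1,3,7-trimethyl-5-phenyl-2,3,3a,4,5,7a-hexahydro-1H-inden-4-yl]-2-methylprop-2-enoic acid
Conditions: LiOH, THF/MeOH/H2O, 50 °C; then 1 M HCl
Reagents that add atoms: lithium hydroxide, [Li+].[OH-]
Why: Saponification of the ethyl ester followed by acidification gives the free acid; no stereocentre is α to a carbonyl group any more, so none can epimerise.

Compound list
1 | (E)-1-methoxy-3-(trimethylsilyloxy)buta-1,3-diene | CO/C=C/C(=C)O[Si](C)(C)C | starting material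
2 | 2-ethylacrolein (2-methylidenebutanal) | CCC(=C)C=O | starting material
3 | 1-ethyl-2-methoxy-4-(trimethylsilyloxy)cyclohex-3-ene-1-carbaldehyde (racemic, diastereomer mixture) | CCC1(C=O)CCC(O[Si](C)(C)C)=CC1OC | intermediate
4 | rac-1-ethyl-4-oxocyclohex-2-ene-1-carbaldehyde | CCC1(C=O)C=CC(=O)CC1 | intermediate
5 | ethyl 2-(triphenyl-λ5-phosphanylidene)propanoate | CCOC(=O)C(C)=P(c1ccccc1)(c1ccccc1)c1ccccc1 | starting material
6 | rac-ethyl (2E)-3-(1-ethyl-4-oxocyclohex-2-en-1-yl)-2-methylprop-2-enoate | CCC1(/C=C(\C)C(=O)OCC)C=CC(=O)CC1 | intermediate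
7 | ethyl (2E)-3-(1-ethyl-4-oxocyclohexa-2,5-dien-1-yl)-2-methylprop-2-enoate | CCC1(/C=C(\C)C(=O)OCC)C=CC(=O)C=C1 | intermediate
8 | phenylboronic acid | OB(O)c1ccccc1 | starting material
9 | ethyl (2E)-3-[(1S,6S)-1-ethyl-4-oxo-6-phenylcyclohex-2-en-1-yl]-2-methylprop-2-enoate | CC[C@@]1(/C=C(\C)C(=O)OCC)C=CC(=O)C[C@H]1c1ccccc1 | intermediate
10 | ethynylmagnesium bromide | C#C[Mg]Br | starting material
11 | ethyl (2E)-3-[(1S,2S,6S)-4-(tert-butyldimethylsilyloxy)-1-ethyl-2-ethynyl-6-phenylcyclohex-3-en-1-yl]-2-methylprop-2-enoate | CC[C@@]1(/C=C(\C)C(=O)OCC)[C@H](C#C)C=C(O[Si](C)(C)C(C)(C)C)C[C@H]1c1ccccc1 | intermediate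
12 | (E)-but-2-enal | C/C=C/C=O | starting material
13 | ethyl (2E)-3-[(1S,2S,3R,6S)-1-ethyl-2-ethynyl-4-oxo-3-[(2R)-4-oxobutan-2-yl]-6-phenylcyclohexyl]-2-methylprop-2-enoate | CC[C@@]1(/C=C(\C)C(=O)OCC)[C@H](C#C)[C@H](C(=O)C[C@H]1c1ccccc1)[C@H](C)CC=O | intermediate
14 | (3R)-3-[(1R,2S,3S,4S)-3-[(1E)-3-ethoxy-2-methyl-3-oxoprop-1-en-1-yl]-3-ethyl-2-ethynyl-6-oxo-4-phenylcyclohexyl]butanoic acid | CC[C@@]1(/C=C(\C)C(=O)OCC)[C@H](C#C)[C@H](C(=O)C[C@H]1c1ccccc1)[C@H](C)CC(=O)O | intermediate
15 | 1,3-dioxoisoindolin-2-yl ester of 14 (stereocentres as in 14) | CC[C@@]1(/C=C(\C)C(=O)OCC)[C@H](C#C)[C@H](C(=O)C[C@H]1c1ccccc1)[C@H](C)CC(=O)ON1C(=O)c2ccccc2C1=O | intermediate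
16 | ethyl (2E)-3-[(1R,3aS,4S,5S,7aR)-4-ethyl-1-methyl-3-methylidene-7-oxo-5-phenyloctahydro-1H-inden-4-yl]-2-methylprop-2-enoate | CC[C@@]1(/C=C(\C)C(=O)OCC)[C@H]2[C@H](C(=O)C[C@H]1c1ccccc1)[C@H](C)CC2=C | intermediate
17 | ethyl (2E)-3-[(1R,3R,3aR,4S,5S,7aR)-4-ethyl-1,3-dimethyl-7-oxo-5-phenyloctahydro-1H-inden-4-yl]-2-methylprop-2-enoate | CC[C@@]1(/C=C(\C)C(=O)OCC)[C@H]2[C@H](C(=O)C[C@H]1c1ccccc1)[C@H](C)C[C@H]2C | intermediate
18 | ethyl (2E)-3-[(1R,3R,3aR,4S,5S,7aR)-4-ethyl-1,3-dimethyl-5-phenyl-7-(trifluoromethanesulfonyloxy)-2,3,3a,4,5,7a-hexahydro-1H-inden-4-yl]-2-methylprop-2-enoate | CC[C@@]1(/C=C(\C)C(=O)OCC)[C@H]2[C@H](C(OS(=O)(=O)C(F)(F)F)=C[C@H]1c1ccccc1)[C@H](C)C[C@H]2C | intermediate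
19 | ethyl ester of the target | CC[C@@]1(/C=C(\C)C(=O)OCC)[C@H]2[C@H](C(C)=C[C@H]1c1ccccc1)[C@H](C)C[C@H]2C | intermediate
20 | (2E)-3-[(1R,3R,3aR,4S,5S,7aR)-4-ethyl-1,3,7-trimethyl-5-phenyl-2,3,3a,4,5,7a-hexahydro-1H-inden-4-yl]-2-methylprop-2-enoic acid | CC[C@@]1(/C=C(\C)C(=O)O)[C@H]2[C@H](C(C)=C[C@H]1c1ccccc1)[C@H](C)C[C@H]2C | target

Total step count: 12. Longest linear sequence: 12 steps.

Steps most likely to fail

Step 8. Hydrogen transfer to the open-chain C2 radical may outrun ring closure, because only the chair with both arms equatorial (phenyl and the C4 alkenyl group axial) can cyclise. The fallback sets out from 14 and comes back at 16.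
- Iododecarboxylation (PhI(OAc)2, I2, hν, CH2Cl2) gives the primary iodide F1.
- Iodine-atom-transfer cyclisation ((Bu3Sn)2 cat., hν, benzene) gives the iodomethylidene hydrindanone F2. This chain contains no hydrogen donor, so an uncyclised radical can only be re-iodinated.
- Radical hydrodeiodination with (Me3Si)3SiH and Et3B/air then gives 16.

Step 6. Several things may go wrong here. The hindered enol ether may add sluggishly to the iminium ion, protodesilylation may take over, facial control may erode, or C7a may epimerise by enolisation towards the more stable cis arrangement. The fallback sets out from 11 and comes back at 14, bypassing 13 and step 7.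
- A TiCl4-promoted Mukaiyama–Michael addition to 4-benzyl-3-[(E)-but-2-enoyl]-1,3-oxazolidin-2-one (the enantiomer that delivers the (R) centre at C1) gives the N-acyloxazolidinone F3. In its chelated s-cis form the benzyl group shields one face of the β-carbon, so a covalently bound auxiliary on a much stronger acceptor takes over the control of C1.
- Cleavage with LiOH/H2O2 at 0 °C gives 14.

Step 9. Facial selectivity at the methylidene group may be poor, or the double bond may migrate into the ring before reduction. The fallback sets out from 16 and comes back at 17.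
- LiBH(s-Bu)3 attacks the ketone from the equatorial side and gives the axial C7 alcohol F4.
- Hydroxyl-directed hydrogenation with [Ir(cod)(PCy3)(py)]PF6 and H2 in CH2Cl2 binds to this axial hydroxyl group, which lies on the same face as H-3a. Hydrogen is delivered from that face and gives the saturated alcohol F5.
- A Dess–Martin oxidation returns 17.

Further compounds
F1 | step 8 | primary iodide from iododecarboxylation of 14 (stereocentres as in 14) | CC[C@@]1(/C=C(\C)C(=O)OCC)[C@H](C#C)[C@H](C(=O)C[C@H]1c1ccccc1)[C@H](C)CI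
F2 | step 8 | 3-(iodomethylidene) analogue of 16 (alkene geometry not controlled) | CC[C@@]1(/C=C(\C)C(=O)OCC)[C@H]2[C@H](C(=O)C[C@H]1c1ccccc1)[C@H](C)CC2=CI
F3 | step 6 | N-acyl-4-benzyloxazolidin-2-one of acid 14 (hand of the auxiliary not drawn) | CC[C@@]1(/C=C(\C)C(=O)OCC)[C@H](C#C)[C@H](C(=O)C[C@H]1c1ccccc1)[C@H](C)CC(=O)N1C(Cc2ccccc2)COC1=O
F4 | step 9 | axial C7 alcohol of 16 (hydroxyl on the face of H-3a) | CC[C@@]1(/C=C(\C)C(=O)OCC)[C@H]2[C@H]([C@@H](O)C[C@H]1c1ccccc1)[C@H](C)CC2=C
F5 | step 9 | axial C7 alcohol of 17 | CC[C@@]1(/C=C(\C)C(=O)OCC)[C@H]2[C@H]([C@@H](O)C[C@H]1c1ccccc1)[C@H](C)C[C@H]2C
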